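**Retrosynthetic overview**

1. Target 18 comes from 17 by hydrogenolysis of the benzylic ethers, and 17 comes from 16 by syn addition of H2 to the flavone C2''=C3'' bond, which sets C2'' and C3'' cis.
2. The strategy rests on C2 of the 5,7-dihydroxyflavanone unit: a benzylic O–CH that carries the 4-methoxyphenyl ring, which is the methylene of an aryl 4-methoxybenzyl ether six atoms from C3. Disconnecting C2–C3 opens pyranone ring C to diazo ketone 15 (forward: rhodium-carbenoid C–H insertion). All three oxygens of the aroyl ring carry 4-methoxybenzyl groups, so either ortho ether gives the same product and no plain ortho benzyl ether competes.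
3. 15 comes from ketone 14 by diazo transfer. 14 comes from 1,3-diketone 12 and phenacyl bromide 7 by C-alkylation and closure of flavone ring C''. 7 comes from phloroacetophenone by three staged etherifications, each under the mildest base that ionises the phenol in question, and bromination.
4. Ring order: flavone ring C'' (step 7), flavanone ring C (step 9), saturation of ring C'' (step 10).

Key step: step 9

Assumption: Rh2(S-DOSP)4 is taken to be the enantiomer that gives the (2R,3R) configuration; if a trial shows the opposite sense, the mirror-image catalyst is used in that step. The enantiomer of the carbene ligand that delivers the (2''R,3''R) configuration is fixed in a trial.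

**Step 1**
Reactants: 1 2',4',6'-trihydroxyacetophenone; 2 4-methoxybenzyl chloride
Product: 3 1-[2,6-dihydroxy-4-(4-methoxybenzyloxy)phenyl]ethanone
Conditions: 2 (1.0 equiv), CsHCO3 (1.1 equiv), MeCN, 60 °C
Reagents that add atoms: none
Why: Regioselective Williamson etherification, in which the hydrogencarbonate ionises only the 4-hydroxyl (para to the acetyl group, the most acidic and the one least engaged in hydrogen bonding to the ketone), so that one equivalent of the chloride etherifies that oxygen, and any bis-ether 4 formed by over-alkylation lies on the route and is combined with the product of step 2.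

**Step 2**
Reactants: 3 1-[2,6-dihydroxy-4-(4-methoxybenzyloxy)phenyl]ethanone; 2 4-methoxybenzyl chloride
Product: 4 1-[2-hydroxy-4,6-bis(4-methoxybenzyloxy)phenyl]ethanone
Conditions: 2 (1.05 equiv), K2CO3, acetone, reflux
Reagents that add atoms: none
Why: Williamson mono-etherification of the symmetric 2,6-diol, which stops after one alkylation because the remaining hydroxyl is locked in a hydrogen bond to the ketone carbonyl.

**Step 3**
Reactants: 4 1-[2-hydroxy-4,6-bis(4-methoxybenzyloxy)phenyl]ethanone; 2 4-methoxybenzyl chloride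
Product: 5 1-[2,4,6-tris(4-methoxybenzyloxy)phenyl]ethanone
Conditions: 2 (1.3 equiv), K2CO3, Bu4NI (cat.), DMF, 70 °C
Reagents that add atoms: none
Why: Williamson etherification of the chelated phenol, forced by the polar solvent, heat and 4-methoxybenzyl iodide formed in situ, while the acetyl group and the two ether groups already present leave the ring too hindered and too electron-poor for C-benzylation.

**Step 4**
Reactants: 5 1-[2,4,6-tris(4-methoxybenzyloxy)phenyl]ethanone
Product: 7 2-bromo-1-[2,4,6-tris(4-methoxybenzyloxy)phenyl]ethanone, via silyl enol ether 6 (not isolated)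
Conditions: LiN(SiMe3)2, Me3SiCl, THF, −78 °C; then N-bromosuccinimide, THF, −78 to 0 °C
Reagents that add atoms: N-bromosuccinimide, O=C1CCC(=O)N1Br; chlorotrimethylsilane, C[Si](C)(C)Cl
Why: Bromination of a preformed trimethylsilyl enol ether, in which the lithium enolate of the methyl ketone (the only enolisable position) is trapped on oxygen and the enol ether takes up bromine much faster than the alkoxy-substituted arene rings, so that nuclear bromination and free HBr are avoided.

**Step 5**
Reactants: 8 2',6'-dihydroxy-4'-methoxyacetophenone; 9 benzyl bromide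
Product: 10 1-[2-(benzyloxy)-6-hydroxy-4-methoxyphenyl]ethanone
Conditions: 9 (1.05 equiv), K2CO3, acetone, reflux
Reagents that add atoms: none
Why: Williamson mono-etherification of a symmetric diol, which stops after one benzylation because the remaining hydroxyl is locked in a hydrogen bond to the ketone.

**Step 6**
Reactants: 10 1-[2-(benzyloxy)-6-hydroxy-4-methoxyphenyl]ethanone; 11 4-methoxybenzoyl chloride
Product: 12 1-[2-(benzyloxy)-6-hydroxy-4-methoxyphenyl]-3-(4-methoxyphenyl)propane-1,3-dione
Conditions: LiN(SiMe3)2 (3.2 equiv), THF, −78 to −10 °C; then 11, −78 °C to rt; aq. HCl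
Reagents that add atoms: none
Why: Claisen-type C-acylation of the dilithium phenoxide–enolate (the one-flask equivalent of a Baker–Venkataraman sequence), in which any O-aroyl ester that forms is moved to carbon by the excess amide base and the acidic diketone is held as its enolate until work-up.

**Step 7**
Reactants: 12 1-[2-(benzyloxy)-6-hydroxy-4-methoxyphenyl]-3-(4-methoxyphenyl)propane-1,3-dione; 7 2-bromo-1-[2,4,6-tris(4-methoxybenzyloxy)phenyl]ethanone
Product: 14 5-(benzyloxy)-7-methoxy-2-(4-methoxyphenyl)-3-{2-oxo-2-[2,4,6-tris(4-methoxybenzyloxy)phenyl]ethyl}-4H-chromen-4-one, via triketone 13 (not isolated)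
Conditions: K2CO3, DMF, 0 °C to rt; then DBU, 90 °C
Reagents that add atoms: none
Why: C-alkylation of the potassium 1,3-diketonate (more acidic and softer than the hydrogen-bonded phenol) with the phenacyl bromide gives triketone 13, whose phenol adds to the anisoyl carbonyl and whose 2-hydroxychromanone form then loses water by base-induced E1cB elimination (the base-mediated variant of the cyclodehydration that ends a Baker–Venkataraman flavone synthesis), conditions that spare the acid-labile 4-methoxybenzyl ethers and avoid acid-catalysed Paal–Knorr furan formation.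

**Step 8**
Reactants: 14 5-(benzyloxy)-7-methoxy-2-(4-methoxyphenyl)-3-{2-oxo-2-[2,4,6-tris(4-methoxybenzyloxy)phenyl]ethyl}-4H-chromen-4-one
Product: 15 5-(benzyloxy)-3-{1-diazo-2-oxo-2-[2,4,6-tris(4-methoxybenzyloxy)phenyl]ethyl}-7-methoxy-2-(4-methoxyphenyl)-4H-chromen-4-one
Conditions: 4-acetamidobenzenesulfonyl azide, DBU, MeCN–CH2Cl2, 0 °C to rt
Reagents that add atoms: 4-acetamidobenzenesulfonyl azide, CC(=O)Nc1ccc(cc1)S(=O)(=O)N=[N+]=[N-]
Why: Regitz diazo transfer, in which DBU enolises the ketone at the methylene flanked by the carbonyl and the chromone C2''=C3'' bond, the enolate attacks the terminal nitrogen of the sulfonyl azide and the triazene collapses to diazo ketone and sulfonamide, as in the preparation of aryl- and vinyl-substituted diazo ketones.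

**Step 9**
Reactants: 15 5-(benzyloxy)-3-{1-diazo-2-oxo-2-[2,4,6-tris(4-methoxybenzyloxy)phenyl]ethyl}-7-methoxy-2-(4-methoxyphenyl)-4H-chromen-4-one
Product: 16 (2R,3R)-3-[5-(benzyloxy)-7-methoxy-2-(4-methoxyphenyl)-4-oxo-4H-chromen-3-yl]-5,7-bis(4-methoxybenzyloxy)-2-(4-methoxyphenyl)chroman-4-one (2,3-cis)
Conditions: Rh2(S-DOSP)4 (dirhodium tetrakis[(S)-N-(4-dodecylbenzenesulfonyl)prolinate], 2 mol%), toluene–hexanes, 0 °C to rt, slow addition of 15
Reagents that add atoms: none
Why: Rh2(S-DOSP)4 (divalent rhodium) expels N2 from 15 to give a rhodium carbenoid at C3 that has the aryl ketone as acceptor and the chromone O1''–C2''=C3'' enol-ether unit as donor, and this carbenoid inserts through a concerted three-centre transition state with hydride-transfer character into a benzylic C–H bond of an ortho 4-methoxybenzyl ether, a bond activated by the ether oxygen and by the anisyl ring. The closest known reaction type is the cyclisation of alpha-diazo ketones that carry an ortho-benzyloxyaryl group to cis-2,3-disubstituted chroman-4-ones under dirhodium tetracarboxylate catalysis. Ring C closes by 1,6-insertion, through a six-membered cyclic transition state made of C3, C4, C4a, C8a, O1 and C2, which forms the C2–C3 bond. C2 is set by which of the two enantiotopic benzylic hydrogens the chiral prolinate pocket presents to the carbenoid and C3 by the carbenoid face left open in that pocket, and because the C–H bond is delivered to carbon in a tight cyclic array the anisyl and flavonyl groups end cis, which corresponds to (2R,3R). The step needs insertion to win over oxonium-ylide formation followed by benzyl shift, over 1,2-hydride shift and over attack at any other benzylic site: the stabilised donor/acceptor carbenoid and the weakly nucleophilic aryl ether oxygens disfavour the ylide, C3'' has no hydrogen to shift, the twisted 2,6-disubstituted aroyl ring holds both ortho OCH2 groups next to the carbenoid, the two ortho ethers are identical so that either insertion gives 16, and the flavone benzyl ether could react only through a seven-membered transition state. Work-up and chromatography avoid base so that the acidic C3–H is not epimerised to the trans isomer.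

**Step 10**
Reactants: 16 (2R,3R)-3-[5-(benzyloxy)-7-methoxy-2-(4-methoxyphenyl)-4-oxo-4H-chromen-3-yl]-5,7-bis(4-methoxybenzyloxy)-2-(4-methoxyphenyl)chroman-4-one
Product: 17 (2R,3R)-3-[(2R,3R)-5-(benzyloxy)-7-methoxy-2-(4-methoxyphenyl)-4-oxochroman-3-yl]-5,7-bis(4-methoxybenzyloxy)-2-(4-methoxyphenyl)chroman-4-one (both rings 2,3-cis)
Conditions: [Ru(cod)(2-methylallyl)2] (10 mol%), SINpEt·HBF4 (1,3-bis[1-(naphthalen-1-yl)ethyl]imidazolinium tetrafluoroborate, 20 mol%, matched enantiomer), KOtBu (19 mol%), hexane, 70 °C, filtered; then 16, H2 (100 bar), toluene, 30 °C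
Reagents that add atoms: none
Why: Proposed new method: the ruthenium bis(carbene) catalyst is known to hydrogenate the C2=C3 bond of 2-substituted chromones and flavones enantioselectively (the closest known reaction type) and is asked here to add H2 across a tetrasubstituted C2''=C3'' bond that carries a branched C3'' substituent; a ruthenium hydride bound to one face of the planar vinylogous ester inserts the alkene and delivers both hydrogens suprafacially, so C2''–H and C3''–H end cis, the ligand enantiomer is chosen so that its facial preference coincides with the bias of the (2R,3R) unit to give (2''R,3''R), the two ketones (each flanked by an ortho alkoxy group and a branched alpha carbon) should react more slowly than the alkene so that the reaction is stopped after one equivalent of H2, and the catalyst is made with a slight deficit of alkoxide so that no base reaches the epimerisable C3–H.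

**Step 11**
Reactants: 17 (2R,3R)-3-[(2R,3R)-5-(benzyloxy)-7-methoxy-2-(4-methoxyphenyl)-4-oxochroman-3-yl]-5,7-bis(4-methoxybenzyloxy)-2-(4-methoxyphenyl)chroman-4-one
Product: 18 (2R,3R)-5,7-dihydroxy-3-[(2R,3R)-5-hydroxy-7-methoxy-2-(4-methoxyphenyl)-4-oxochroman-3-yl]-2-(4-methoxyphenyl)chroman-4-one (CNP0184936.2)
Conditions: H2 (1 atm), 10% Pd/C, EtOAc–MeOH, rt
Reagents that add atoms: none
Why: Hydrogenolysis of one benzyl and two 4-methoxybenzyl aryl ethers under neutral conditions, in which the primary exocyclic benzylic C–O bonds are cleaved faster than the secondary ring C2–O1 bonds and the absence of base leaves the four stereocentres untouched.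

**Compound list**

1 | 2',4',6'-trihydroxyacetophenone | CC(=O)c1c(O)cc(O)cc1O | starting material
2 | 4-methoxybenzyl chloride | COc1ccc(CCl)cc1 | starting material
3 | 1-[2,6-dihydroxy-4-(4-methoxybenzyloxy)phenyl]ethanone | CC(=O)c1c(O)cc(OCc2ccc(OC)cc2)cc1O | intermediate
4 | 1-[2-hydroxy-4,6-bis(4-methoxybenzyloxy)phenyl]ethanone | CC(=O)c1c(O)cc(OCc2ccc(OC)cc2)cc1OCc1ccc(OC)cc1 | intermediate
5 | 1-[2,4,6-tris(4-methoxybenzyloxy)phenyl]ethanone | CC(=O)c1c(OCc2ccc(OC)cc2)cc(OCc2ccc(OC)cc2)cc1OCc1ccc(OC)cc1 | intermediate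
6 | trimethylsilyl enol ether of 5, trimethyl({1-[2,4,6-tris(4-methoxybenzyloxy)phenyl]ethenyl}oxy)silane | C=C(O[Si](C)(C)C)c1c(OCc2ccc(OC)cc2)cc(OCc2ccc(OC)cc2)cc1OCc1ccc(OC)cc1 | intermediate
7 | 2-bromo-1-[2,4,6-tris(4-methoxybenzyloxy)phenyl]ethanone | BrCC(=O)c1c(OCc2ccc(OC)cc2)cc(OCc2ccc(OC)cc2)cc1OCc1ccc(OC)cc1 | intermediate
8 | 2',6'-dihydroxy-4'-methoxyacetophenone | CC(=O)c1c(O)cc(OC)cc1O | starting material
9 | benzyl bromide | BrCc1ccccc1 | starting material
10 | 1-[2-(benzyloxy)-6-hydroxy-4-methoxyphenyl]ethanone | CC(=O)c1c(O)cc(OC)cc1OCc1ccccc1 | intermediate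
11 | 4-methoxybenzoyl chloride | COc1ccc(C(Cl)=O)cc1 | starting material
12 | 1-[2-(benzyloxy)-6-hydroxy-4-methoxyphenyl]-3-(4-methoxyphenyl)propane-1,3-dione | COc1ccc(C(=O)CC(=O)c2c(O)cc(OC)cc2OCc2ccccc2)cc1 | intermediate
13 | 1-[2-(benzyloxy)-6-hydroxy-4-methoxyphenyl]-2-(4-methoxybenzoyl)-4-[2,4,6-tris(4-methoxybenzyloxy)phenyl]butane-1,4-dione (triketone, C2 unassigned) | COc1ccc(C(=O)C(CC(=O)c2c(OCc3ccc(OC)cc3)cc(OCc3ccc(OC)cc3)cc2OCc2ccc(OC)cc2)C(=O)c2c(O)cc(OC)cc2OCc2ccccc2)cc1 | intermediate
14 | 5-(benzyloxy)-7-methoxy-2-(4-methoxyphenyl)-3-{2-oxo-2-[2,4,6-tris(4-methoxybenzyloxy)phenyl]ethyl}-4H-chromen-4-one | COc1ccc(-c2oc3cc(OC)cc(OCc4ccccc4)c3c(=O)c2CC(=O)c2c(OCc3ccc(OC)cc3)cc(OCc3ccc(OC)cc3)cc2OCc2ccc(OC)cc2)cc1 | intermediate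
15 | 5-(benzyloxy)-3-{1-diazo-2-oxo-2-[2,4,6-tris(4-methoxybenzyloxy)phenyl]ethyl}-7-methoxy-2-(4-methoxyphenyl)-4H-chromen-4-one | COc1ccc(-c2oc3cc(OC)cc(OCc4ccccc4)c3c(=O)c2C(=[N+]=[N-])C(=O)c2c(OCc3ccc(OC)cc3)cc(OCc3ccc(OC)cc3)cc2OCc2ccc(OC)cc2)cc1 | intermediate
16 | (2R,3R)-3-[5-(benzyloxy)-7-methoxy-2-(4-methoxyphenyl)-4-oxo-4H-chromen-3-yl]-5,7-bis(4-methoxybenzyloxy)-2-(4-methoxyphenyl)chroman-4-one (2,3-cis) | COc1ccc([C@@H]2Oc3cc(OCc4ccc(OC)cc4)cc(OCc4ccc(OC)cc4)c3C(=O)[C@@H]2c2c(-c3ccc(OC)cc3)oc3cc(OC)cc(OCc4ccccc4)c3c2=O)cc1 | intermediate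
17 | (2R,3R)-3-[(2R,3R)-5-(benzyloxy)-7-methoxy-2-(4-methoxyphenyl)-4-oxochroman-3-yl]-5,7-bis(4-methoxybenzyloxy)-2-(4-methoxyphenyl)chroman-4-one (cis in both rings) | COc1ccc([C@@H]2Oc3cc(OCc4ccc(OC)cc4)cc(OCc4ccc(OC)cc4)c3C(=O)[C@@H]2[C@H]2C(=O)c3c(OCc4ccccc4)cc(OC)cc3O[C@H]2c2ccc(OC)cc2)cc1 | intermediate
18 | (2R,3R)-5,7-dihydroxy-3-[(2R,3R)-5-hydroxy-7-methoxy-2-(4-methoxyphenyl)-4-oxochroman-3-yl]-2-(4-methoxyphenyl)chroman-4-one (cis in both rings) | COc1ccc([C@@H]2Oc3cc(O)cc(O)c3C(=O)[C@@H]2[C@H]2C(=O)c3c(O)cc(OC)cc3O[C@H]2c2ccc(OC)cc2)cc1 | target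

**Step count**

Total steps: 11. Longest linear sequence: 9 steps (steps 1, 2, 3, 4, 7, 8, 9, 10, 11); the branch through steps 5 and 6 joins at step 7.

**Steps most likely to fail**

Step 10 (the labelled step). The tetrasubstituted C2''=C3'' bond may take up no hydrogen, the ketones may be reduced as well, hydrogen may be delivered to the wrong face, or traces of alkoxide may epimerise C3. The fallback sets out from 16 and uses known heterogeneous chemistry. Hydrogenolysis over 10% Pd/C (H2, 1 atm, EtOAc–MeOH) removes the three benzylic ethers and should give (2R,3R)-5,7-dihydroxy-3-[5-hydroxy-7-methoxy-2-(4-methoxyphenyl)-4-oxo-4H-chromen-3-yl]-2-(4-methoxyphenyl)chroman-4-one F1. Continued hydrogenation of F1 over Pd/C at raised pressure (H2, 50 bar, EtOAc–AcOH) is the known syn hydrogenation of a chromone C2=C3 bond on a metal surface and adds both hydrogens from one face, so ring C'' should again be 2'',3''-cis. The face is then chosen by the existing (2R,3R) unit, the (2''S,3''S) isomer is removed by preparative HPLC, and the sequence comes back to the route at 18.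

Step 9. The carbenoid may be diverted to an oxonium ylide with benzyl shift, or the insertion may proceed with poor enantio- or cis-selectivity. The fallback sets out from 14 and builds ring C without a carbenoid. Chelation-assisted cleavage of one ortho 4-methoxybenzyl ether (MgBr2·OEt2, toluene–Et2O, rt; the ether next to the ketone is lost faster than the para ether and the flavone benzyl ether) should give 5-(benzyloxy)-3-{2-[2-hydroxy-4,6-bis(4-methoxybenzyloxy)phenyl]-2-oxoethyl}-7-methoxy-2-(4-methoxyphenyl)-4H-chromen-4-one F2. Knoevenagel condensation of the active methylene of F2 with 4-methoxybenzaldehyde (piperidine, EtOH, reflux) and ring closure of the resulting chalcone by oxa-Michael addition should give racemic trans-3-[5-(benzyloxy)-7-methoxy-2-(4-methoxyphenyl)-4-oxo-4H-chromen-3-yl]-5,7-bis(4-methoxybenzyloxy)-2-(4-methoxyphenyl)chroman-4-one F3. Preparative HPLC on a chiral stationary phase then separates the trans enantiomer (2R,3S)-3-[5-(benzyloxy)-7-methoxy-2-(4-methoxyphenyl)-4-oxo-4H-chromen-3-yl]-5,7-bis(4-methoxybenzyloxy)-2-(4-methoxyphenyl)chroman-4-one F4. Deprotonation of F4 at C3 (LiN(SiMe3)2, THF, −78 °C) and kinetic protonation of the enolate with 2,6-di-tert-butylphenol from the face opposite the C2 anisyl group should invert C3 only, and the sequence comes back to the route at 16.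

Step 7. Alkylation may occur at the phenoxide oxygen instead of the diketone carbon, or ring closure and loss of water may stay incomplete under base. The fallback sets out from 12 and attaches the side chain by cross-coupling instead. Cyclodehydration of 12 (TsOH cat., toluene, reflux) should give 5-(benzyloxy)-7-methoxy-2-(4-methoxyphenyl)-4H-chromen-4-one F5. Lithiation at C3 (LiN(iPr)2, THF, −78 °C) and quenching with I2 should give 5-(benzyloxy)-3-iodo-7-methoxy-2-(4-methoxyphenyl)-4H-chromen-4-one F6. Palladium-catalysed alpha-arylation of ketone 5 with F6 (Pd2(dba)3, Xantphos, K3PO4, toluene, 90 °C) should form the C3''–CH2 bond and come back to the route at 14; bromide 7 is then not needed.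

**Further compounds**

F1 | step 10 | (2R,3R)-5,7-dihydroxy-3-[5-hydroxy-7-methoxy-2-(4-methoxyphenyl)-4-oxo-4H-chromen-3-yl]-2-(4-methoxyphenyl)chroman-4-one | COc1ccc([C@@H]2Oc3cc(O)cc(O)c3C(=O)[C@@H]2c2c(-c3ccc(OC)cc3)oc3cc(OC)cc(O)c3c2=O)cc1
F2 | step 9 | 5-(benzyloxy)-3-{2-[2-hydroxy-4,6-bis(4-methoxybenzyloxy)phenyl]-2-oxoethyl}-7-methoxy-2-(4-methoxyphenyl)-4H-chromen-4-one | COc1ccc(-c2oc3cc(OC)cc(OCc4ccccc4)c3c(=O)c2CC(=O)c2c(O)cc(OCc3ccc(OC)cc3)cc2OCc2ccc(OC)cc2)cc1
F3 | step 9 | racemic trans-3-[5-(benzyloxy)-7-methoxy-2-(4-methoxyphenyl)-4-oxo-4H-chromen-3-yl]-5,7-bis(4-methoxybenzyloxy)-2-(4-methoxyphenyl)chroman-4-one, (2R,3S) and (2S,3R) | COc1ccc([C@@H]2Oc3cc(OCc4ccc(OC)cc4)cc(OCc4ccc(OC)cc4)c3C(=O)[C@H]2c2c(-c3ccc(OC)cc3)oc3cc(OC)cc(OCc4ccccc4)c3c2=O)cc1.COc1ccc([C@H]2Oc3cc(OCc4ccc(OC)cc4)cc(OCc4ccc(OC)cc4)c3C(=O)[C@@H]2c2c(-c3ccc(OC)cc3)oc3cc(OC)cc(OCc4ccccc4)c3c2=O)cc1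
F4 | step 9 | (2R,3S)-3-[5-(benzyloxy)-7-methoxy-2-(4-methoxyphenyl)-4-oxo-4H-chromen-3-yl]-5,7-bis(4-methoxybenzyloxy)-2-(4-methoxyphenyl)chroman-4-one (2,3-trans) | COc1ccc([C@@H]2Oc3cc(OCc4ccc(OC)cc4)cc(OCc4ccc(OC)cc4)c3C(=O)[C@H]2c2c(-c3ccc(OC)cc3)oc3cc(OC)cc(OCc4ccccc4)c3c2=O)cc1
F5 | step 7 | 5-(benzyloxy)-7-methoxy-2-(4-methoxyphenyl)-4H-chromen-4-one | COc1ccc(-c2cc(=O)c3c(OCc4ccccc4)cc(OC)cc3o2)cc1
F6 | step 7 | 5-(benzyloxy)-3-iodo-7-methoxy-2-(4-methoxyphenyl)-4H-chromen-4-one | COc1ccc(-c2oc3cc(OC)cc(OCc4ccccc4)c3c(=O)c2I)cc1
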